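Atoms C1–C6 of the germacrane ring, with the Z C4=C5 olefin, the C4 methyl and the syn oxygens on C2 and C3, map onto the six-membered ring of ent-toluene cis-dihydrodiol; C7–C10 are spliced in between C6 and C1. A single anionic oxy-Cope rearrangement does this: it breaks C1–C6, forms C8–C9, the ring-cis C1=C10 olefin and the C6 ketone, and sets C8 and C9. Its precursor is a cyclohexenol acetonide with, on C6, the hydroxyl and an E 2-(4-methoxybenzyloxy)vinyl group and, cis to it on C1, a 2,2-dimethyl-4H-1,3-dioxin-5-yl group that locks O9 trans to C1 and carries C14.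

Key step: step 12

Remarks and assumptions (chemistry)
- Germacrane numbering is used throughout (ring C1–C10, lactone carbons C11–C13, C14 on C10, C15 on C4). "α" is the face of the six-membered ring that carries O2 and O3; "β" is the other face.
- Read from the target: ring centres 2R,3S,6R,7S,8S,9S; the O9 ester is (R)-2-methylbutanoate; the O8 ester is (2S,3S)-2,3-dimethyloxirane-2-carboxylate (epoxyangelate).
- The C7=C8 enol ether of the precursor is E. The C9=C10 enol ether is Z by the sequence rule (O9 cis to C14), but O9 is trans to C1, which is what the chair needs; the dioxin ring fixes this geometry.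
- A cis-diol gives the cis-epoxide on the same face only with net retention at both carbons (two inversions at one carbon); step 21 is built for that.
- Assumption: toluene dioxygenase oxidises 4-iodotoluene at the ring bond next to iodine, with the facial sense known for iodoarenes.
- Assumption: in step 21 chloride is drawn at C3; opening at C2 would give the same epoxide.
- (R)-2-Methylbutanoic acid, angelic acid and 2,2-dimethyl-1,3-dioxan-5-one are taken as commercial.

Step 1
Reactants: 1 4-iodotoluene
Product: 2 (1S,2S)-3-iodo-6-methylcyclohexa-3,5-diene-1,2-diol (iodine on future C1, hydroxyls on future C2 and C3)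
Conditions: E. coli JM109(pDTG601) whole cells expressing toluene dioxygenase, glucose, air, phosphate buffer pH 7, 30 °C
Reagents that add atoms: dioxygen, O=O
Why: Enzymatic arene cis-dihydroxylation, in which the dioxygenase oxidises the ring bond next to the larger para substituent (iodine) from one face and so sets both carbinol centres in the sense that, once iodine is removed, is the mirror image of the usual toluene diol.

Step 2
Reactants: 2 iodo diene diol
Product: 3 acetonide of 2, (3aS,7aS)-7-iodo-2,2,4-trimethyl-3a,7a-dihydro-1,3-benzodioxole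
Conditions: 2,2-dimethoxypropane, TsOH·H2O (cat.), acetone, 0 °C
Reagents that add atoms: 2,2-dimethoxypropane, COC(C)(C)OC
Why: Acid-catalysed transketalisation of the cis-diol gives the cis-fused dioxolane and blocks dehydration to the phenol.

Step 3
Reactants: 3 iodo diene acetonide
Product: 4 (3aS,7aR)-2,2,4-trimethyl-3a,7a-dihydro-1,3-benzodioxole (acetonide of ent-toluene cis-dihydrodiol)
Conditions: Pd(OAc)2 (5 mol%), PPh3 (10 mol%), HCO2H, Et3N, DMF, 40 °C
Reagents that add atoms: none
Why: Palladium-catalysed formate transfer hydrogenolysis of the alkenyl iodide (oxidative addition, decarboxylation of the formate, C–H reductive elimination) removes iodine and leaves the diene untouched.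

Step 4
Reactants: 4 diene acetonide
Product: 5 (3aS,7aR)-2,2,4-trimethyl-3a,6,7,7a-tetrahydro-1,3-benzodioxole (only the C4=C5 olefin left)
Conditions: KO2C–N=N–CO2K, AcOH, MeOH, 0 °C to rt
Reagents that add atoms: none
Why: Diimide reduction, in which concerted syn hydrogen transfer goes to the cis-disubstituted C1=C6 bond much faster than to the trisubstituted C4=C5 bond.

Step 5
Reactants: 5 cyclohexene acetonide
Product: 6 (4S,5R)-4,5-(isopropylidenedioxy)-3-methylcyclohex-2-en-1-one (C6 ketone, C1 methylene)
Conditions: Mn(OAc)3·2H2O (10 mol%), t-BuOOH, 3 Å MS, EtOAc, rt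
Reagents that add atoms: tert-butyl hydroperoxide, CC(C)(C)OO
Why: Radical allylic C–H oxidation catalysed by trivalent manganese acetate takes the ring methylene next to the olefinic CH (C6) to the ketone, the regiochemistry that turns 1-methylcyclohexenes into 3-methylcyclohexenones.

Step 6
Reactants: 6 enone
Product: 7 cross-conjugated trimethylsilyl dienol ether of 6 (C6(OSiMe3)=C1, C4=C5)
Conditions: LiN(iPr)2, Me3SiCl, THF, −78 °C
Reagents that add atoms: chlorotrimethylsilane, C[Si](C)(C)Cl
Why: Kinetic deprotonation at the α′ methylene (C1) with silylation of the enolate in the flask at −78 °C gives the enol silane before the C2 oxygen can be expelled.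

Step 7
Reactants: 8 2,2-dimethyl-1,3-dioxan-5-one
Product: 9 2,2-dimethyl-4H-1,3-dioxin-5-yl trifluoromethanesulfonate
Conditions: KN(SiMe3)2, PhNTf2, THF, −78 °C
Reagents that add atoms: N-phenylbis(trifluoromethanesulfonimide), O=S(=O)(N(c1ccccc1)S(=O)(=O)C(F)(F)F)C(F)(F)F
Why: Enolisation and O-triflation give the cyclic enol triflate, in which the ring holds the enol oxygen cis to the CH2O carbon.

Step 8
Reactants: 7 enol silane; 9 dioxinyl triflate
Product: 10 enone 6 carrying the 2,2-dimethyl-4H-1,3-dioxin-5-yl group on C1, on the β face (trans to O2)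
Conditions: Pd2(dba)3 (2.5 mol%), P(t-Bu)3 (10 mol%), Bu3SnF, toluene, 60 °C
Reagents that add atoms: none
Why: Palladium-catalysed α-alkenylation of a ketone enol silane through its tin enolate (transmetalation to the alkenylpalladium triflate, then reductive elimination) forms C1–C10 without strong base, and palladium takes C1 on the face away from the dioxolane, so C10 ends anti to the acetonide.

Step 9
Reactants: 11 4-methoxybenzyl alcohol; 12 trichloroethylene
Product: 13 (E)-1,2-dichlorovinyl 4-methoxybenzyl ether
Conditions: KH, THF, 0 °C; then 12, −50 °C to rt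
Reagents that add atoms: none
Why: The alkoxide adds to dichloroacetylene formed in the flask from trichloroethylene (elimination–addition), giving the dichlorovinyl ether as a masked alkoxyacetylene.

Step 10
Reactants: 10 C1-dioxinyl enone; 13 dichlorovinyl ether
Product: 15 C6 tertiary propargylic alcohol with the (4-methoxybenzyloxy)ethynyl group β and the hydroxyl α, via lithium alkoxyethynide 14 (not isolated)
Conditions: 13, n-BuLi (2 equiv), THF, −78 to −40 °C; CeCl3, −78 °C; then 10; H2O
Reagents that add atoms: none
Why: Butyllithium converts 13 into the lithium alkoxyacetylide (elimination, then chlorine–lithium exchange), whose cerium derivative adds 1,2 to the enolisable ketone by axial attack antiperiplanar to the axial C1–H on the face away from the dioxolane, so the alkynyl group ends cis to the C1 alkenyl group.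

Step 11
Reactants: 15 propargylic alcohol
Product: 16 cis-1,6-dialkenylcyclohexenol: C6 α-OH and β (E)-2-(4-methoxybenzyloxy)vinyl, C1 β-dioxinyl, C2/C3 acetonide α
Conditions: LiAlH4, THF, 0 °C to rt; then Na2SO4·10H2O
Reagents that add atoms: none
Why: Alkoxide-directed trans-hydroalumination of the propargylic alcohol followed by protonolysis of the alkenyl–aluminium bond gives the E olefin, as in the LiAlH4 reduction of propargylic alcohols to E allylic alcohols.

Step 12
Reactants: 16 dialkenylcyclohexenol
Product: 19 ten-membered C6 ketone (2R,3S,8S,9S) with Z C4=C5 and ring-cis C1=C10, via potassium alkoxide 17 (not isolated), via potassium enolate 18 (not isolated)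
Conditions: KH, 18-crown-6, THF, 0 °C to rt; then AcOH, THF, −78 °C
Reagents that add atoms: none
Why: KH forms the C6 alkoxide and the crown ether strips the cation, so the oxyanion drives a concerted suprafacial [3,3] shift of the 1,5-diene C8=C7–C6–C1–C10=C9 (anionic oxy-Cope rearrangement of a cis-1,2-dialkenylcyclohexanol is the closest known reaction type) that forms C8–C9 and C1=C10 while C1–C6 breaks, and gives the C7 enolate regiospecifically. The ten-membered ring is not closed by an exo or endo cyclisation but by ring expansion: the new C8–C9 bond completes a chair array fused to the six-membered ring, whose shared C1–C6 bond is cut in the same event, and the dioxin ring is carried along as a 1,3-dioxane. C8 and C9 are set by chirality transfer from C6 and C1 through the chair, since the E enol ether puts O8 equatorial and the dioxin ring holds O9 trans to C1 and therefore equatorial, which gives the trans-8,9-diol in the 8S,9S sense. The step needs the chair with the C1–C2 bond pseudoaxial (ring-cis C1=C10) to win over the chair with C2 pseudoequatorial, which would give the ring-trans olefin and the opposite sense at C8/C9. The required chair derives from the half-chair that keeps the branched C1 substituent pseudoequatorial and the allylic C3–O bond pseudoaxial next to the C4 methyl (A(1,2) strain), whereas the competing half-chair sets the naked C6 oxyanion syn-axial to O2. The enolate is protonated at −78 °C because loss of the C8 ether needs a rotation about C7–C8 that brings C8–O into line with the enolate π system.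

Step 13
Reactants: 19 ten-membered ketone; 20 methyl bromoacetate
Product: 21 C7-alkylated keto ester (C7–CH2CO2Me, C11 cis to O8)
Conditions: LiN(SiMe3)2, THF, −78 °C; then 20, −78 to −45 °C
Reagents that add atoms: none
Why: Kinetic α′ deprotonation at C7 gives the lithium enolate, lithium is held between the enolate oxygen and the C8 ether oxygen, and the bromoacetate enters anti to ring carbon C9 on the open face of this chelate (Fráter–Seebach-type alkylation), which places C11 cis to O8.

Step 14
Reactants: 21 keto ester
Product: 23 (6S,7S) hydroxy acid (C6 epimeric to the target), via hydroxy ester 22 (not isolated)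
Conditions: Zn(BH4)2, Et2O, −20 °C; then LiOH, THF/H2O, 0 °C; AcOH to pH 5
Reagents that add atoms: lithium hydroxide, [Li+].[OH-]
Why: Chelation-controlled 1,2-reduction in which zinc bridges the C6 carbonyl and the C8 ether oxygen and hydride adds axially to the chelate with C11 and C9 equatorial, giving predictably the 6S alcohol (O6 cis to C11); LiOH then hydrolyses the ester and reopens any cis-lactone.

Step 15
Reactants: 23 hydroxy acid
Product: 24 trans-fused 6,12-lactone (6R,7S)
Conditions: PPh3, DIAD, THF, 0 °C
Reagents that add atoms: none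
Why: Mitsunobu lactonisation, in which the allylic C6 alcohol is activated as its oxyphosphonium ion and displaced by the carboxylate in a 5-exo-tet SN2 closure with inversion, turning the 6S alcohol into the 6R trans-lactone of the target.

Step 16
Reactants: 24 lactone
Product: 25 C11 diethylphosphono lactone (C11 epimers, of no consequence)
Conditions: LiN(iPr)2 (2.2 equiv), ClP(O)(OEt)2, THF, −78 °C to rt
Reagents that add atoms: diethyl chlorophosphate, CCOP(=O)(Cl)OCC
Why: O-Phosphorylation of the lactone enolate and base-induced 1,3-phosphorus shift of the enol phosphate give the α-phosphono lactone, a masked α-methylene lactone that can be unveiled under mild conditions at the end.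

Step 17
Reactants: 25 phosphono lactone
Product: 26 9,14-diol (C2/C3 acetonide retained)
Conditions: PPTS (cat.), MeOH, 0 °C to rt
Reagents that add atoms: none
Why: Acid-catalysed transketalisation cleaves the six-membered 1,3-dioxane acetonide far faster than the cis-fused dioxolane, the selectivity known from mixed five- and six-membered isopropylidene acetals of sugars.

Step 18
Reactants: 26 9,14-diol
Product: 28 C14 methyl ester with free 9-OH, via C14 carboxylic acid 27 (not isolated)
Conditions: TEMPO (cat.), PhI(OAc)2, MeCN/H2O, rt; then Me3SiCHN2, MeOH/toluene, 0 °C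
Reagents that add atoms: water, O; (trimethylsilyl)diazomethane, C[Si](C)(C)C=[N+]=[N-]
Why: The oxoammonium ion oxidises the primary allylic alcohol in preference to the secondary one and, in water, carries the aldehyde hydrate on to the acid, which the diazoalkane methylates.

Step 19
Reactants: 28 hydroxy ester; 29 (R)-2-methylbutanoic acid
Product: 30 O9 (R)-2-methylbutanoate
Conditions: DCC, DMAP (cat.), CH2Cl2, 0 °C to rt
Reagents that add atoms: none
Why: Steglich esterification of the secondary allylic alcohol through the acylpyridinium ion, under conditions too mild to epimerise the α-methyl acid.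

Step 20
Reactants: 30 O9 ester
Product: 31 2,3-cis-diol
Conditions: AcOH/H2O (4:1), 40 °C
Reagents that add atoms: none
Why: Mild aqueous acid hydrolyses the remaining isopropylidene acetal through its oxocarbenium ion while the PMB ether, the esters and the phosphonate survive.

Step 21
Reactants: 31 2,3-diol
Product: 34 2,3-cis-epoxide (2R,3S) with O8 still PMB-protected, via cyclic orthoacetate 32 (not isolated), via chloro acetate 33 (not isolated)
Conditions: MeC(OMe)3, PPTS (cat.), CH2Cl2, rt; Me3SiCl, CH2Cl2, 0 °C to rt; K2CO3, MeOH, 0 °C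
Reagents that add atoms: none
Why: Orthoester-based diol-to-epoxide conversion with net retention, in which the cyclic orthoacetate is ionised to the acetoxonium ion, chloride opens it at the allylic carbon with inversion, and methanolysis of the acetate frees the neighbouring alkoxide, which closes the ring by a second inversion (3-exo-tet), so the epoxide keeps both C–O configurations of the cis-diol.

Step 22
Reactants: 34 epoxide PMB ether
Product: 35 C8 alcohol
Conditions: DDQ, CH2Cl2/pH 7 buffer, 0 °C
Reagents that add atoms: none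
Why: Oxidative cleavage of the p-methoxybenzyl ether (hydride abstraction, hydrolysis of the oxocarbenium ion) under buffered conditions that leave the epoxide, esters and phosphonate intact.

Step 23
Reactants: 36 angelic acid
Product: 37 (Z)-2-methylbut-2-en-1-ol
Conditions: LiAlH4, Et2O, 0 °C; then Na2SO4·10H2O
Reagents that add atoms: none
Why: Hydride reduction of the carboxylic acid to the primary allylic alcohol without change of the olefin geometry.

Step 24
Reactants: 37 (Z)-allylic alcohol
Product: 38 (2R,3S)-(2,3-dimethyloxiran-2-yl)methanol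
Conditions: Ti(OiPr)4, D-(−)-diethyl tartrate, t-BuOOH, 4 Å MS, CH2Cl2, −20 °C
Reagents that add atoms: tert-butyl hydroperoxide, CC(C)(C)OO
Why: Sharpless asymmetric epoxidation, in which the D-tartrate–titanium complex delivers oxygen to the face that gives the 2R,3S epoxy alcohol while the Z olefin fixes the trans relation of the two methyl groups.

Step 25
Reactants: 38 epoxy alcohol
Product: 39 (2S,3S)-2,3-dimethyloxirane-2-carboxylic acid
Conditions: TEMPO (cat.), PhI(OAc)2, MeCN/H2O, 0 °C to rt
Reagents that add atoms: water, O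
Why: Oxoammonium oxidation of the primary alcohol through the aldehyde hydrate to the acid under near-neutral conditions that the epoxide tolerates.

Step 26
Reactants: 35 C8 alcohol; 39 epoxy acid
Product: 40 O8 epoxyangelate with the C11 phosphonate still in place
Conditions: 39, 2,4,6-trichlorobenzoyl chloride, Et3N, THF; then 35, DMAP, toluene, rt
Reagents that add atoms: none
Why: Yamaguchi esterification, in which the mixed trichlorobenzoic anhydride passes the hindered glycidic acyl group to the C8 alcohol through the acylpyridinium ion before the neighbouring O9 ester can migrate.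

Step 27
Reactants: 40 phosphonate
Product: 41 CNP0485260.1
Conditions: K2CO3, aq. HCHO (37%), THF, 0 °C
Reagents that add atoms: formaldehyde, C=O
Why: Horner–Wadsworth–Emmons olefination of the phosphonate-stabilised lactone carbanion with formaldehyde installs the exocyclic C11=C13 methylene under carbonate conditions mild enough for the two esters and two epoxides.

Compound list
1 | 4-iodotoluene | Cc1ccc(I)cc1 | starting material
2 | (1S,2S)-3-iodo-6-methylcyclohexa-3,5-diene-1,2-diol | CC1=CC=C(I)[C@@H](O)[C@H]1O | intermediate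
3 | (3aS,7aS)-7-iodo-2,2,4-trimethyl-3a,7a-dihydro-1,3-benzodioxole | CC1=CC=C(I)[C@H]2OC(C)(C)O[C@@H]12 | intermediate
4 | (3aS,7aR)-2,2,4-trimethyl-3a,7a-dihydro-1,3-benzodioxole | CC1=CC=C[C@H]2OC(C)(C)O[C@@H]12 | intermediate
5 | (3aS,7aR)-2,2,4-trimethyl-3a,6,7,7a-tetrahydro-1,3-benzodioxole | CC1=CCC[C@H]2OC(C)(C)O[C@@H]12 | intermediate
6 | (4S,5R)-4,5-(isopropylidenedioxy)-3-methylcyclohex-2-en-1-one | CC1=CC(=O)C[C@H]2OC(C)(C)O[C@@H]12 | intermediate
7 | trimethylsilyl dienol ether of 6 (C6(OSiMe3)=C1) | CC1=CC(O[Si](C)(C)C)=C[C@H]2OC(C)(C)O[C@@H]12 | intermediate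
8 | 2,2-dimethyl-1,3-dioxan-5-one | CC1(C)OCC(=O)CO1 | starting material
9 | 2,2-dimethyl-4H-1,3-dioxin-5-yl trifluoromethanesulfonate | CC1(C)OCC(OS(=O)(=O)C(F)(F)F)=CO1 | intermediate
10 | enone 6 with a β 2,2-dimethyl-4H-1,3-dioxin-5-yl group on C1 (anti to the acetonide) | CC1=CC(=O)[C@H](C3=COC(C)(C)OC3)[C@H]2OC(C)(C)O[C@@H]12 | intermediate
11 | 4-methoxybenzyl alcohol | COc1ccc(CO)cc1 | starting material
12 | trichloroethylene | ClC=C(Cl)Cl | starting material
13 | (E)-1,2-dichlorovinyl 4-methoxybenzyl ether | COc1ccc(CO/C(Cl)=C\Cl)cc1 | intermediate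
14 | lithium 2-(4-methoxybenzyloxy)ethynide | [Li+].[C-]#COCc1ccc(OC)cc1 | intermediate
15 | C6 propargylic alcohol (β alkynyl, α OH; C1 β dioxinyl) | CC1=C[C@](O)(C#COCc3ccc(OC)cc3)[C@H](C4=COC(C)(C)OC4)[C@H]2OC(C)(C)O[C@@H]12 | intermediate
16 | cis-1,6-dialkenylcyclohexenol (C6 α OH and β E-alkoxyvinyl; C1 β dioxinyl; acetonide α) | CC1=C[C@](O)(/C=C/OCc3ccc(OC)cc3)[C@H](C4=COC(C)(C)OC4)[C@H]2OC(C)(C)O[C@@H]12 | intermediate
17 | potassium C6 alkoxide of 16 | CC1=C[C@]([O-])(/C=C/OCc3ccc(OC)cc3)[C@H](C4=COC(C)(C)OC4)[C@H]2OC(C)(C)O[C@@H]12.[K+] | intermediate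
18 | potassium C6–C7 enolate of 19 (C5 trans to C8) | [C@H]1(OCc5ccc(OC)cc5)/C=C(\[O-])/C=C(/C)[C@@H]3OC(C)(C)O[C@@H]3/C=C4/COC(C)(C)O[C@@H]41.[K+] | intermediate
19 | ten-membered C6 ketone, (2R,3S,8S,9S): O8 PMB, O9/O14 acetonide, C2/C3 acetonide, Z C4=C5, ring-cis C1=C10 | O=C1/C=C(/C)[C@@H]3OC(C)(C)O[C@@H]3/C=C4/COC(C)(C)O[C@@H]4[C@@H](OCc5ccc(OC)cc5)C1 | intermediate
20 | methyl bromoacetate | COC(=O)CBr | starting material
21 | C7-(methoxycarbonylmethyl) ketone (C11 cis to O8) | O=C1/C=C(/C)[C@@H]3OC(C)(C)O[C@@H]3/C=C4/COC(C)(C)O[C@@H]4[C@@H](OCc5ccc(OC)cc5)[C@H]1CC(=O)OC | intermediate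
22 | (6S,7S) hydroxy methyl ester | O[C@H]1/C=C(/C)[C@@H]3OC(C)(C)O[C@@H]3/C=C4/COC(C)(C)O[C@@H]4[C@@H](OCc5ccc(OC)cc5)[C@H]1CC(=O)OC | intermediate
23 | (6S,7S) hydroxy acid | O[C@H]1/C=C(/C)[C@@H]3OC(C)(C)O[C@@H]3/C=C4/COC(C)(C)O[C@@H]4[C@@H](OCc5ccc(OC)cc5)[C@H]1CC(=O)O | intermediate
24 | trans-fused 6,12-lactone, (6R,7S) | O=C1O[C@@H]2/C=C(/C)[C@@H]3OC(C)(C)O[C@@H]3/C=C4/COC(C)(C)O[C@@H]4[C@@H](OCc5ccc(OC)cc5)[C@H]2C1 | intermediate
25 | C11 diethylphosphono lactone | O=C1O[C@@H]2/C=C(/C)[C@@H]3OC(C)(C)O[C@@H]3/C=C4/COC(C)(C)O[C@@H]4[C@@H](OCc5ccc(OC)cc5)[C@H]2C1P(=O)(OCC)OCC | intermediate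
26 | 9,14-diol | O=C1O[C@@H]2/C=C(/C)[C@@H]3OC(C)(C)O[C@@H]3/C=C(/CO)[C@H](O)[C@@H](OCc5ccc(OC)cc5)[C@H]2C1P(=O)(OCC)OCC | intermediate
27 | C14 carboxylic acid, 9-ol | O=C1O[C@@H]2/C=C(/C)[C@@H]3OC(C)(C)O[C@@H]3/C=C(/C(=O)O)[C@H](O)[C@@H](OCc5ccc(OC)cc5)[C@H]2C1P(=O)(OCC)OCC | intermediate
28 | C14 methyl ester, 9-ol | O=C1O[C@@H]2/C=C(/C)[C@@H]3OC(C)(C)O[C@@H]3/C=C(/C(=O)OC)[C@H](O)[C@@H](OCc5ccc(OC)cc5)[C@H]2C1P(=O)(OCC)OCC | intermediate
29 | (R)-2-methylbutanoic acid | CC[C@@H](C)C(=O)O | starting material
30 | O9 (R)-2-methylbutanoate | O=C1O[C@@H]2/C=C(/C)[C@@H]3OC(C)(C)O[C@@H]3/C=C(/C(=O)OC)[C@H](OC(=O)[C@H](C)CC)[C@@H](OCc5ccc(OC)cc5)[C@H]2C1P(=O)(OCC)OCC | intermediate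
31 | 2,3-cis-diol | O=C1O[C@@H]2/C=C(/C)[C@H](O)[C@H](O)/C=C(/C(=O)OC)[C@H](OC(=O)[C@H](C)CC)[C@@H](OCc5ccc(OC)cc5)[C@H]2C1P(=O)(OCC)OCC | intermediate
32 | 2,3-cyclic methyl orthoacetate | O=C1O[C@@H]2/C=C(/C)[C@@H]3OC(C)(OC)O[C@@H]3/C=C(/C(=O)OC)[C@H](OC(=O)[C@H](C)CC)[C@@H](OCc5ccc(OC)cc5)[C@H]2C1P(=O)(OCC)OCC | intermediate
33 | 3-chloro 2-acetate (C3 inverted) | O=C1O[C@@H]2/C=C(/C)[C@@H](Cl)[C@H](OC(C)=O)/C=C(/C(=O)OC)[C@H](OC(=O)[C@H](C)CC)[C@@H](OCc5ccc(OC)cc5)[C@H]2C1P(=O)(OCC)OCC | intermediate
34 | (2R,3S) cis-epoxide, O8 PMB | O=C1O[C@@H]2/C=C(/C)[C@@H]3O[C@@H]3/C=C(/C(=O)OC)[C@H](OC(=O)[C@H](C)CC)[C@@H](OCc5ccc(OC)cc5)[C@H]2C1P(=O)(OCC)OCC | intermediate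
35 | C8 alcohol | O=C1O[C@@H]2/C=C(/C)[C@@H]3O[C@@H]3/C=C(/C(=O)OC)[C@H](OC(=O)[C@H](C)CC)[C@@H](O)[C@H]2C1P(=O)(OCC)OCC | intermediate
36 | angelic acid, (Z)-2-methylbut-2-enoic acid | C/C=C(/C)C(=O)O | starting material
37 | (Z)-2-methylbut-2-en-1-ol | C/C=C(/C)CO | intermediate
38 | (2R,3S)-(2,3-dimethyloxiran-2-yl)methanol | OC[C@@]1(C)O[C@H]1C | intermediate
39 | (2S,3S)-2,3-dimethyloxirane-2-carboxylic acid | OC(=O)[C@@]1(C)O[C@H]1C | intermediate
40 | O8 epoxyangelate, C11 phosphonate | O=C1O[C@@H]2/C=C(/C)[C@@H]3O[C@@H]3/C=C(/C(=O)OC)[C@H](OC(=O)[C@H](C)CC)[C@@H](OC(=O)[C@@]6(C)O[C@H]6C)[C@H]2C1P(=O)(OCC)OCC | intermediate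
41 | CNP0485260.1 | C=C1C(=O)O[C@@H]2/C=C(/C)[C@@H]3O[C@@H]3/C=C(/C(=O)OC)[C@H](OC(=O)[C@H](C)CC)[C@@H](OC(=O)[C@@]3(C)O[C@H]3C)[C@@H]12 | target

Total step count: 27. Longest linear sequence: 22 steps (1–6, 8, 10–22, 26, 27).

Steps most likely to fail

Step 12. The naked potassium enolate may expel the C8 p-methoxybenzyloxide (β-elimination) while the rearrangement is still running or during the quench, and part of the material may pass through the competing chair. The fallback sets out from 16 and rejoins the route at 21 without passing through 19. After the rearrangement (KN(SiMe3)2, 18-crown-6, THF) the enolate is not protonated but silylated in the flask with Et3SiCl at −78 °C, giving the triethylsilyl enol ether F1 of the ring-expanded ketone, so the β-alkoxy enolate never meets a protic quench or a warm-up. MeLi then cleaves the enol silane regiospecifically to the lithium enolate F2, which is alkylated with 20 under the chelate control of step 13. This does not correct the chair selection.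

Step 8. The tin enolate may lose the C2 oxygen by β-elimination and aromatise, or transmetalate too slowly so that the enol silane reverts to 6. The fallback sets out from 7 and returns to 10. N-Bromosuccinimide in THF at −78 °C converts the enol silane into the α′-bromo enone F3 (bromine on C1, anti to the dioxolane). Activated zinc then gives the bromozinc enolate F4, a Reformatsky-type reagent, and zerovalent palladium (Pd(PPh3)4) couples it with triflate 9 in a Negishi-type reaction. This reaches the same C1–C10 bond without fluoride, tin or an amide base.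

Step 13. The bromoacetate may attack the other enolate face if the lithium chelate with O8 does not form, giving the C7 epimer. The fallback sets out from 19 and returns to 21. The lithium enolate is added to methyl glyoxylate to give the aldol F5; mesylation and elimination (MsCl, Et3N, then DBU) give the C7=C11 alkylidene keto ester F6. Conjugate reduction with [(Ph3P)CuH]6 and protonation of the resulting enolate at low temperature then set C7 by delivering hydrogen, not carbon, to the face the enolate prefers. A wrong facial preference in the alkylation thus becomes the right one here.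

Further compounds
F1 | step 12 | triethylsilyl enol ether of 19 (C6(OSiEt3)=C7, C5 trans to C8) | [C@H]1(OCc5ccc(OC)cc5)/C=C(\O[Si](CC)(CC)CC)/C=C(/C)[C@@H]3OC(C)(C)O[C@@H]3/C=C4/COC(C)(C)O[C@@H]41
F2 | step 12 | lithium C6–C7 enolate of 19 | [C@H]1(OCc5ccc(OC)cc5)/C=C(\[O-])/C=C(/C)[C@@H]3OC(C)(C)O[C@@H]3/C=C4/COC(C)(C)O[C@@H]41.[Li+]
F3 | step 8 | α′-bromo enone (bromine on C1, β) | CC1=CC(=O)[C@H](Br)[C@H]2OC(C)(C)O[C@@H]12
F4 | step 8 | bromozinc enolate of 6 (C6(OZnBr)=C1) | CC1=CC(O[Zn]Br)=C[C@H]2OC(C)(C)O[C@@H]12
F5 | step 13 | glyoxylate aldol of 19 (C7–CH(OH)CO2Me) | O=C1/C=C(/C)[C@@H]3OC(C)(C)O[C@@H]3/C=C4/COC(C)(C)O[C@@H]4[C@@H](OCc5ccc(OC)cc5)C1C(O)C(=O)OC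
F6 | step 13 | C7=C11 alkylidene keto ester | O=C1/C=C(/C)[C@@H]3OC(C)(C)O[C@@H]3/C=C4/COC(C)(C)O[C@@H]4[C@@H](OCc5ccc(OC)cc5)C1=CC(=O)OC
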